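**Assumptions**

- The target is taken exactly as the SMILES defines it: (2R,3R,4R,5S,6E,8S) in the nonene chain (C1–C9 as in the name of 25) and (2S,3S) in the hydroxypentyl arm.
- The sense of induction of the chiral nickel catalysts in steps 3, 11 and 13 is taken as written; if a first run shows the opposite sense, the mirror-image ligand is used and nothing else changes.

**Retrosynthetic overview**

1. C7–C8 is the last bond: a nickel-catalysed enantioconvergent reductive coupling of the (E)-alkenyl bromide (ring A half, C2–C5 already set) with the racemic 1-chloroethyl pyranone of ring B. It runs through a planar pyranonyl-ethyl radical, and the catalyst sets C8.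
2. The two other CH(CH3)–pyranone centres (C2 of the chain, C2 of the arm) come from the same radical manifold: enantioconvergent nickel acyl couplings of 2-(1-chloroethyl)pyranone with acid chlorides. The neighbouring carbinols follow by Felkin (arm) or chelate-plus-Felkin (chain) hydride reduction.
3. C4–C5 come from an Evans syn aldol of a propanoyl imide with (E)-3-bromo-2-methylpropenal, which also brings in the alkenyl bromide.
4. Rings: ring A and ring B are the same pyranone, made first and only once from pentan-3-one and propanoic acid. All later steps functionalise its ethyl groups; no ring is closed afterwards.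

**Route**

Step 1
Reactants: 1 pentan-3-one + 2 propanoic acid (2.5 equiv)
Product: 3 2,6-diethyl-3,5-dimethyl-4H-pyran-4-one
Conditions: polyphosphoric acid, 100 °C, 4 h
Reagents that add atoms: none
Why: Polyphosphoric acid turns propanoic acid into a mixed anhydride that C-acylates both α-carbons of the ketone enol, and the resulting 3,5,7-trione cyclodehydrates in the same medium (acid-mediated double acylation/cyclodehydration, the classical pyranone synthesis from a ketone and a carboxylic acid); no stereocentre is formed.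

Step 2
Reactants: 3
Product: 5 2-(1-chloroethyl)-6-ethyl-3,5-dimethyl-4H-pyran-4-one (racemate), via lithium dienolate 4 (not isolated)
Conditions: LiN(SiMe3)2 (1.05 equiv), THF, −78 °C; cannulated into C2Cl6 (1.3 equiv), THF, −78 °C
Reagents that add atoms: hexachloroethane, ClC(Cl)(Cl)C(Cl)(Cl)Cl
Why: Lateral (vinylogous) deprotonation of one 2-ethyl group gives the extended dienolate 4, which is chlorinated at its exocyclic carbon by the positive-chlorine donor (lateral lithiation/electrophilic chlorination), inverse addition keeping the more acidic product away from unreacted 4; the new centre is deliberately racemic.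

Step 3
Reactants: 5 + 6 propanoyl chloride (1.5 equiv)
Product: 7 2-ethyl-3,5-dimethyl-6-[(2R)-3-oxopentan-2-yl]-4H-pyran-4-one
Conditions: NiCl2(MeOCH2CH2OMe) (10 mol%), (R,R)-Ph-BOX [2,2'-(propane-2,2-diyl)bis(4-phenyl-4,5-dihydro-1,3-oxazole)] (22 mol%), Mn powder (3 equiv), 2,6-dimethylbenzoic acid (0.75 equiv), THF/DMA 7:3, 20 °C
Reagents that add atoms: none
Why: Proposed new method: halogen abstraction from either enantiomer of 5 by low-valent nickel gives one planar secondary radical, stabilised through the pyranone like a benzylic or α-carbonyl radical, the chiral acyl–nickel complex formed from 6 captures it, and reductive elimination from trivalent nickel sets the centre as R under ligand control while the neutral, weakly acidic medium leaves the new α-centre alone; the closest known reaction is the nickel-catalysed asymmetric reductive acyl cross-coupling of secondary benzylic chlorides with acid chlorides (Reisman type).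

Step 4
Reactants: 7
Product: 8 2-ethyl-6-[(2S,3S)-3-hydroxypentan-2-yl]-3,5-dimethyl-4H-pyran-4-one
Conditions: LiBH(s-Bu)3 (1.2 equiv), THF, −78 °C; then NaOH, H2O2, H2O, 0 °C
Reagents that add atoms: none
Why: Felkin–Anh-controlled reduction by a bulky hydride (substrate-controlled diastereoselective ketone reduction): with the pyranonyl group anti to the incoming hydride and the small hydrogen flanking its path, (R)-7 gives the 2,3-anti (2S,3S) alcohol, and at −78 °C reduction outruns enolisation so that C2 is kept.

Step 5
Reactants: 8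
Product: 10 2-(1-chloroethyl)-6-[(2S,3S)-3-hydroxypentan-2-yl]-3,5-dimethyl-4H-pyran-4-one (both epimers at the CHCl carbon), via dilithio dienolate 9 (not isolated)
Conditions: LiN(SiMe3)2 (2.2 equiv), THF, −78 °C; cannulated into C2Cl6 (1.5 equiv), THF, −78 °C; AcOH, −78 °C
Reagents that add atoms: hexachloroethane, ClC(Cl)(Cl)C(Cl)(Cl)Cl
Why: The hydroxyl is deprotonated first and the second equivalent of base then removes a proton from the unbranched ethyl group, the only lateral CH2 and remote from the alkoxide, after which chlorination as in step 2 gives the radical precursor (lateral lithiation/electrophilic chlorination); the carbinol centres are untouched and the CHCl centre may stay a mixture because step 13 is stereoconvergent.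

Step 6
Reactants: 11 2-methylprop-2-enal (methacrolein)
Product: 13 (2E)-3-bromo-2-methylprop-2-enal, via dibromide 12 (not isolated)
Conditions: Br2 (1.0 equiv), CH2Cl2, −78 → 0 °C; then Et3N (1.2 equiv), 0 °C → rt
Reagents that add atoms: bromine, BrBr
Why: Bromine adds across the alkene and triethylamine then removes HBr, which can only involve a C3 hydrogen and the C2 bromine because C2 carries no hydrogen, giving the β-bromo enal as the more stable E isomer (bromination/dehydrobromination).

Step 7
Reactants: 6 propanoyl chloride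
Product: 14 (4S)-4-benzyl-3-propanoyl-1,3-oxazolidin-2-one
Conditions: (4S)-4-benzyl-1,3-oxazolidin-2-one (1.0 equiv), Et3N (1.3 equiv), DMAP (10 mol%), CH2Cl2, 0 °C → rt
Reagents that add atoms: (4S)-4-benzyl-1,3-oxazolidin-2-one (chiral auxiliary), O=C1N[C@@H](Cc2ccccc2)CO1
Why: DMAP-catalysed N-acylation attaches the propanoyl unit to the oxazolidinone auxiliary (acyl transfer); no new stereocentre.

Step 8
Reactants: 14 + 13 (1.2 equiv)
Product: 16 (4S)-4-benzyl-3-[(2S,3S,4E)-5-bromo-3-hydroxy-2,4-dimethylpent-4-enoyl]-1,3-oxazolidin-2-one, via boron enolate 15 (not isolated)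
Conditions: Bu2BOTf (1.1 equiv), i-Pr2NEt (1.2 equiv), CH2Cl2, 0 °C; 13, −78 → 0 °C; pH 7 buffer, MeOH, H2O2, 0 °C
Reagents that add atoms: none
Why: Evans syn aldol: soft enolisation gives the Z boron enolate 15, which adds to the non-enolisable enal through a chair Zimmerman–Traxler transition state on the face away from the benzyl group, setting C2 and C3 as (2S,3S), syn, and leaving the E alkenyl bromide untouched.

Step 9
Reactants: 16
Product: 17 (4S)-4-benzyl-3-[(2S,3S,4E)-5-bromo-2,4-dimethyl-3-(triethylsilyloxy)pent-4-enoyl]-1,3-oxazolidin-2-one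
Conditions: Et3SiOTf (1.2 equiv), 2,6-lutidine (1.5 equiv), CH2Cl2, −78 → 0 °C
Reagents that add atoms: triethylsilyl trifluoromethanesulfonate (protecting group), CC[Si](CC)(CC)OS(=O)(=O)C(F)(F)F
Why: Silylation of the secondary alcohol (silyl ether protection) so that the acid can later be turned into an acid chloride; triethylsilyl is chosen because mild acid removes it in step 12.

Step 10
Reactants: 17
Product: 19 (2S,3S,4E)-5-bromo-2,4-dimethyl-3-(triethylsilyloxy)pent-4-enoic acid, via peroxy acid 18 (not isolated)
Conditions: LiOH (2 equiv), H2O2 (4 equiv), THF/H2O 3:1, 0 °C; then Na2SO3 (aq.); HCl (aq.) to pH 4, 0 °C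
Reagents that add atoms: hydrogen peroxide, OO
Why: Evans hydroperoxide cleavage: the hydroperoxide anion attacks the exocyclic imide carbonyl selectively, sulfite reduces the peroxy acid 18 to the acid, and the mild conditions neither epimerise C2 nor touch the silyl ether or the alkenyl bromide.

Step 11
Reactants: 19 (1.3 equiv) + 5 (1.0 equiv)
Product: 21 2-[(2S,4S,5S,6E)-7-bromo-4,6-dimethyl-3-oxo-5-(triethylsilyloxy)hept-6-en-2-yl]-6-ethyl-3,5-dimethyl-4H-pyran-4-one, via acid chloride 20 (not isolated)
Conditions: 1-chloro-N,N,2-trimethylprop-1-en-1-amine (1.05 equiv on 19), CH2Cl2, 0 °C → rt, evaporate; then 5, NiCl2(MeOCH2CH2OMe) (10 mol%), (S,S)-Ph-BOX (22 mol%), Mn powder (3 equiv), 2,6-dimethylbenzoic acid (0.75 equiv), THF/DMA 7:3, 20 °C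
Reagents that add atoms: none
Why: Proposed new method: the acid is converted under neutral conditions into acid chloride 20, zerovalent nickel inserts into its C–Cl bond far faster than into the hindered trisubstituted alkenyl bromide (no iodide additive, and 20 is kept in excess so that no chloride 5 remains once the C–Br bond could compete), the pyranonyl-ethyl radical from either enantiomer of 5 is captured by the acyl–nickel complex, and the mirror-image ligand of step 3 now sets the new centre as S; the closest known reaction is again the Reisman-type asymmetric reductive acyl cross-coupling.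

Step 12
Reactants: 21
Product: 24 2-[(2R,3R,4R,5S,6E)-7-bromo-3,5-dihydroxy-4,6-dimethylhept-6-en-2-yl]-6-ethyl-3,5-dimethyl-4H-pyran-4-one, via hydroxy ketone 22 (not isolated), via boron chelate 23 (not isolated)
Conditions: PPTS (0.2 equiv), MeOH, 0 °C → rt, evaporate; then Et2BOMe (1.2 equiv), THF/MeOH 4:1, −78 °C; NaBH4 (1.5 equiv), −78 °C; AcOH; MeOH co-evaporation
Reagents that add atoms: none
Why: Acidic methanolysis frees the β-hydroxyl (silyl ether cleavage), its diethylboron chelate 23 is reduced by external hydride delivered axially to the six-membered chelate (Narasaka–Prasad reduction) to give the 1,3-syn diol, and this same face is the Felkin face with respect to C2 (pyranonyl group anti to hydride), so both controls reinforce to set C3 as R while C2, C4 and C5 are not touched at −78 °C.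

Step 13
Reactants: 24 (1.0 equiv) + 10 (1.5 equiv)
Product: 25 CNP0408419.10, 2-[(2R,3R,4R,5S,6E,8S)-3,5-dihydroxy-8-{6-[(2S,3S)-3-hydroxypentan-2-yl]-3,5-dimethyl-4-oxo-4H-pyran-2-yl}-4,6-dimethylnon-6-en-2-yl]-6-ethyl-3,5-dimethyl-4H-pyran-4-one
Conditions: NiCl2(MeOCH2CH2OMe) (10 mol%), (3aR,3a'R,8aS,8a'S)-2,2'-(cyclopropane-1,1-diyl)bis(3a,8a-dihydro-8H-indeno[1,2-d][1,3]oxazole) (12 mol%), Mn powder (3 equiv), NaI (0.5 equiv), DMA, 0 °C, 24 h
Reagents that add atoms: none
Why: Proposed new method: zerovalent nickel adds oxidatively to the alkenyl bromide with retention of the E geometry, halogen abstraction from either epimer of 10 gives the same planar pyranonyl-ethyl radical, and its capture and reductive elimination at the chiral bis(oxazoline) nickel centre form C7–C8 and set C8 as S under catalyst control, free hydroxyls being tolerated in manganese-driven cross-electrophile coupling; the closest known reaction is the nickel-catalysed enantioconvergent reductive coupling of alkenyl bromides with secondary benzylic chlorides (Reisman type).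

**Compound list**

1 | pentan-3-one | CCC(=O)CC | starting material
2 | propanoic acid | CCC(=O)O | starting material
3 | 2,6-diethyl-3,5-dimethyl-4H-pyran-4-one | CCc1oc(CC)c(C)c(=O)c1C | intermediate
4 | lithium 6-ethyl-2-ethylidene-3,5-dimethyl-2H-pyran-4-olate (lithium dienolate of 3) | CC=C1OC(CC)=C(C)C(O[Li])=C1C | intermediate
5 | 2-(1-chloroethyl)-6-ethyl-3,5-dimethyl-4H-pyran-4-one (racemate) | CCc1oc(C(C)Cl)c(C)c(=O)c1C | intermediate
6 | propanoyl chloride | CCC(=O)Cl | starting material
7 | 2-ethyl-3,5-dimethyl-6-[(2R)-3-oxopentan-2-yl]-4H-pyran-4-one | CCC(=O)[C@H](C)c1oc(CC)c(C)c(=O)c1C | intermediate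
8 | 2-ethyl-6-[(2S,3S)-3-hydroxypentan-2-yl]-3,5-dimethyl-4H-pyran-4-one | CCc1oc([C@@H](C)[C@@H](O)CC)c(C)c(=O)c1C | intermediate
9 | dilithio dienolate of 8 (lithium alkoxide at C3 of the arm, lithium 2-ethylidene-2H-pyran-4-olate) | CC=C1OC([C@@H](C)[C@@H](O[Li])CC)=C(C)C(O[Li])=C1C | intermediate
10 | 2-(1-chloroethyl)-6-[(2S,3S)-3-hydroxypentan-2-yl]-3,5-dimethyl-4H-pyran-4-one (both epimers at the CHCl carbon) | CC(Cl)c1oc([C@@H](C)[C@@H](O)CC)c(C)c(=O)c1C | intermediate
11 | 2-methylprop-2-enal (methacrolein) | CC(=C)C=O | starting material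
12 | 2,3-dibromo-2-methylpropanal | CC(Br)(CBr)C=O | intermediate
13 | (2E)-3-bromo-2-methylprop-2-enal | O=C/C(C)=C/Br | intermediate
14 | (4S)-4-benzyl-3-propanoyl-1,3-oxazolidin-2-one | CCC(=O)N1[C@@H](Cc2ccccc2)COC1=O | intermediate
15 | dibutylboron (Z)-enolate of 14 | CCCCB(CCCC)O/C(=C\C)N1[C@@H](Cc2ccccc2)COC1=O | intermediate
16 | (4S)-4-benzyl-3-[(2S,3S,4E)-5-bromo-3-hydroxy-2,4-dimethylpent-4-enoyl]-1,3-oxazolidin-2-one | O=C(N1[C@@H](Cc2ccccc2)COC1=O)[C@@H](C)[C@H](O)/C(C)=C/Br | intermediate
17 | (4S)-4-benzyl-3-[(2S,3S,4E)-5-bromo-2,4-dimethyl-3-(triethylsilyloxy)pent-4-enoyl]-1,3-oxazolidin-2-one | O=C(N1[C@@H](Cc2ccccc2)COC1=O)[C@@H](C)[C@H](O[Si](CC)(CC)CC)/C(C)=C/Br | intermediate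
18 | (2S,3S,4E)-5-bromo-2,4-dimethyl-3-(triethylsilyloxy)pent-4-eneperoxoic acid | OOC(=O)[C@@H](C)[C@H](O[Si](CC)(CC)CC)/C(C)=C/Br | intermediate
19 | (2S,3S,4E)-5-bromo-2,4-dimethyl-3-(triethylsilyloxy)pent-4-enoic acid | OC(=O)[C@@H](C)[C@H](O[Si](CC)(CC)CC)/C(C)=C/Br | intermediate
20 | (2S,3S,4E)-5-bromo-2,4-dimethyl-3-(triethylsilyloxy)pent-4-enoyl chloride | ClC(=O)[C@@H](C)[C@H](O[Si](CC)(CC)CC)/C(C)=C/Br | intermediate
21 | 2-[(2S,4S,5S,6E)-7-bromo-4,6-dimethyl-3-oxo-5-(triethylsilyloxy)hept-6-en-2-yl]-6-ethyl-3,5-dimethyl-4H-pyran-4-one | CCc1oc([C@H](C)C(=O)[C@@H](C)[C@H](O[Si](CC)(CC)CC)/C(C)=C/Br)c(C)c(=O)c1C | intermediate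
22 | 2-[(2S,4S,5S,6E)-7-bromo-5-hydroxy-4,6-dimethyl-3-oxohept-6-en-2-yl]-6-ethyl-3,5-dimethyl-4H-pyran-4-one | CCc1oc([C@H](C)C(=O)[C@@H](C)[C@H](O)/C(C)=C/Br)c(C)c(=O)c1C | intermediate
23 | O-diethylboryl chelate of 22 (diethylborinate at the C5 oxygen) | CCc1oc([C@H](C)C(=O)[C@@H](C)[C@H](OB(CC)CC)/C(C)=C/Br)c(C)c(=O)c1C | intermediate
24 | 2-[(2R,3R,4R,5S,6E)-7-bromo-3,5-dihydroxy-4,6-dimethylhept-6-en-2-yl]-6-ethyl-3,5-dimethyl-4H-pyran-4-one | CCc1oc([C@H](C)[C@H](O)[C@@H](C)[C@H](O)/C(C)=C/Br)c(C)c(=O)c1C | intermediate
25 | CNP0408419.10, 2-[(2R,3R,4R,5S,6E,8S)-3,5-dihydroxy-8-{6-[(2S,3S)-3-hydroxypentan-2-yl]-3,5-dimethyl-4-oxo-4H-pyran-2-yl}-4,6-dimethylnon-6-en-2-yl]-6-ethyl-3,5-dimethyl-4H-pyran-4-one | CCc1oc([C@H](C)[C@H](O)[C@@H](C)[C@H](O)/C(C)=C/[C@H](C)c2oc([C@@H](C)[C@@H](O)CC)c(C)c(=O)c2C)c(C)c(=O)c1C | target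

**Step count and risks**

Total steps: 13. Longest linear sequence: 7 steps (step 6 or step 7, then steps 8, 9, 10, 11, 12 and 13).

The three steps most likely to fail:

Step 13 (final union). Both partners are new substrate classes for this coupling: a trisubstituted alkenyl bromide carrying a free diol, and a pyranonyl chloride in place of a benzylic one. The catalyst must also override five existing stereocentres, and homodimerisation of 10 or direct reduction of its C–Cl bond by manganese can compete. The fallback makes C8 by asymmetric hydrometalation instead of halogen abstraction. It sets out from 10, which is dehydrochlorinated (DBU, toluene, 80 °C) to 2-ethenyl-6-[(2S,3S)-3-hydroxypentan-2-yl]-3,5-dimethyl-4H-pyran-4-one F1. A nickel hydride formed from NiI2, a chiral bis(oxazoline) ligand, (MeO)2MeSiH and KF in DMA adds across the vinyl group of F1 in the Markovnikov sense, which places nickel on the carbon next to the ring; this species is then coupled with alkenyl bromide 24 (enantioselective hydroalkenylation of a vinylarene-type olefin). The fallback comes back to the route at 25.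

Step 11 (acyl coupling in the presence of the alkenyl bromide). The C–Br bond may be attacked by low-valent nickel, the acid chloride is α-branched and hindered, and the chiral acid chloride may be mismatched with the ligand. The fallback replaces the radical coupling by a polar Claisen-type acylation and drops steps 9 and 10. It sets out from 16, which is converted (AlMe3, MeONHMe·HCl, CH2Cl2, −10 °C) into (2S,3S,4E)-5-bromo-3-hydroxy-N-methoxy-N,2,4-trimethylpent-4-enamide F2. Lithium dienolate 4 (3 equiv, THF, −78 °C) adds to F2 to give hydroxy ketone 22 together with its C2 epimer 2-[(2R,4S,5S,6E)-7-bromo-5-hydroxy-4,6-dimethyl-3-oxohept-6-en-2-yl]-6-ethyl-3,5-dimethyl-4H-pyran-4-one F3. The pair is reduced as in the second half of step 12, where the reinforcing chelate and Felkin preferences favour the diol derived from 22. The epimeric diol 2-[(2S,3R,4R,5S,6E)-7-bromo-3,5-dihydroxy-4,6-dimethylhept-6-en-2-yl]-6-ethyl-3,5-dimethyl-4H-pyran-4-one F4 is removed by chromatography. The fallback comes back to the route at 24.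

Step 3 (first use of the pyranonyl chloride as radical precursor, with step 4 depending on it). The chloride may homodimerise, and the α-centre of 7, which lies between a ketone and the pyranone, may lose enantiopurity before or during the reduction. The fallback gives up the asymmetric coupling for this arm. It sets out from lithium dienolate 4 (made from 3 as in step 2), which is acylated with N-methoxy-N-methylpropanamide (CCC(=O)N(C)OC; THF, −78 °C) to racemic 2-ethyl-3,5-dimethyl-6-(3-oxopentan-2-yl)-4H-pyran-4-one F5. Reduction with LiBH(s-Bu)3 as in step 4 gives the racemic anti alcohol, that is 8 plus its enantiomer 2-ethyl-6-[(2R,3R)-3-hydroxypentan-2-yl]-3,5-dimethyl-4H-pyran-4-one F6. The two are separated by preparative HPLC on a chiral stationary phase, and the fallback comes back to the route at 8.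

**Further compounds**

F1 | step 13 | 2-ethenyl-6-[(2S,3S)-3-hydroxypentan-2-yl]-3,5-dimethyl-4H-pyran-4-one | C=Cc1oc([C@@H](C)[C@@H](O)CC)c(C)c(=O)c1C
F2 | step 11 | (2S,3S,4E)-5-bromo-3-hydroxy-N-methoxy-N,2,4-trimethylpent-4-enamide | CON(C)C(=O)[C@@H](C)[C@H](O)/C(C)=C/Br
F3 | step 11 | 2-[(2R,4S,5S,6E)-7-bromo-5-hydroxy-4,6-dimethyl-3-oxohept-6-en-2-yl]-6-ethyl-3,5-dimethyl-4H-pyran-4-one | CCc1oc([C@@H](C)C(=O)[C@@H](C)[C@H](O)/C(C)=C/Br)c(C)c(=O)c1C
F4 | step 11 | 2-[(2S,3R,4R,5S,6E)-7-bromo-3,5-dihydroxy-4,6-dimethylhept-6-en-2-yl]-6-ethyl-3,5-dimethyl-4H-pyran-4-one | CCc1oc([C@@H](C)[C@H](O)[C@@H](C)[C@H](O)/C(C)=C/Br)c(C)c(=O)c1C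
F5 | step 3 | 2-ethyl-3,5-dimethyl-6-(3-oxopentan-2-yl)-4H-pyran-4-one (racemate) | CCC(=O)C(C)c1oc(CC)c(C)c(=O)c1C
F6 | step 3 | 2-ethyl-6-[(2R,3R)-3-hydroxypentan-2-yl]-3,5-dimethyl-4H-pyran-4-one | CCc1oc([C@H](C)[C@H](O)CC)c(C)c(=O)c1C
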